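**Retrosynthetic overview**
1. The route rests on the C3–C4 bond of ring C. It ties the aroyl carbon C4 (on ring A) to C3, a benzylic, ketone-alpha CH that carries ring B and epimerises with base. This bond is therefore made late, by a base-free, radical, enantioconvergent nickel coupling (13 → 14) that closes ring C and sets C3.
2. O1–C2 and C2–C3 go back to phenoxide opening of aryl oxirane 8 by salicylate 10, and 8 goes back to aldehyde 7 plus a sulfonium methylide.
3. Ring B: the 1,1-dimethylallyl group at C5' comes from an aromatic Claisen shift of the 4-O-prenyl ether of 2,3,4-trihydroxybenzaldehyde (1). Ring A comes from methyl 2,4-dihydroxybenzoate (9).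
4. Order of rings: rings A and B are bought, ring C is the only ring formed (step 10), and one MOM cleavage ends the route.

Key step: step 10

Assumption: the sense of induction of the bis(oxazoline) ligand in this new ring closure cannot be predicted with certainty. The (R,R)-ligand is written, and its (S,S)-antipode would be used if a first run gave the 3R ketone.

**Route**

Step 1
Reactants: 1 2,3,4-trihydroxybenzaldehyde; 2 prenyl bromide (1-bromo-3-methylbut-2-ene)
Product: 3 2,3-dihydroxy-4-[(3-methylbut-2-en-1-yl)oxy]benzaldehyde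
Conditions: NaHCO3 (1.5 equiv), 2 (1.05 equiv), DMF, 40 °C, Ar
Reagents that add atoms: none
Why: Williamson etherification under a weak base, in which hydrogencarbonate should ionise only the most acidic phenol (the 4-OH para to the formyl group, the 2-OH being held in a hydrogen bond to the aldehyde), so that one equivalent of the allylic bromide alkylates O-4.

Step 2
Reactants: 3 2,3-dihydroxy-4-[(3-methylbut-2-en-1-yl)oxy]benzaldehyde
Product: 4 2,3-bis(methoxymethoxy)-4-[(3-methylbut-2-en-1-yl)oxy]benzaldehyde
Conditions: MOMCl (3 equiv), i-Pr2NEt (4 equiv), CH2Cl2, 0 → 40 °C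
Reagents that add atoms: chloromethyl methyl ether (MOMCl), COCCl
Why: Standard acetal protection (O-alkylation with MOMCl and a hindered amine) of the two remaining phenols, with excess reagent and gentle warming to overcome the hydrogen-bonded 2-OH.

Step 3
Reactants: 4 2,3-bis(methoxymethoxy)-4-[(3-methylbut-2-en-1-yl)oxy]benzaldehyde
Product: 6 4-hydroxy-2,3-bis(methoxymethoxy)-5-(2-methylbut-3-en-2-yl)benzaldehyde, via ortho-dienone 5 (not isolated)
Conditions: PhNEt2, 190 °C, sealed tube, Ar
Reagents that add atoms: none
Why: Aromatic Claisen rearrangement, in which the [3,3] shift should deliver the allyl unit through its dimethyl-substituted terminus to C5 (the only free ortho position, since C3 carries OMOM and the para carbon C1 the formyl group), dienone 5 then tautomerising to the phenol in a non-acidic medium that spares the MOM ethers.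

Step 4
Reactants: 6 4-hydroxy-2,3-bis(methoxymethoxy)-5-(2-methylbut-3-en-2-yl)benzaldehyde
Product: 7 4-methoxy-2,3-bis(methoxymethoxy)-5-(2-methylbut-3-en-2-yl)benzaldehyde
Conditions: MeI, K2CO3, DMF, rt
Reagents that add atoms: iodomethane, CI
Why: Williamson methylation of the hindered but acidic 4-OH (para to the aldehyde) with the small electrophile MeI, which also removes the phenol that could later add to the neighbouring 1,1-dimethylallyl group.

Step 5
Reactants: 7 4-methoxy-2,3-bis(methoxymethoxy)-5-(2-methylbut-3-en-2-yl)benzaldehyde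
Product: 8 rac-2-[4-methoxy-2,3-bis(methoxymethoxy)-5-(2-methylbut-3-en-2-yl)phenyl]oxirane
Conditions: Me3S+ I−, KOt-Bu, DMSO/THF, 0 °C → rt; used crude after a basic aqueous work-up
Reagents that add atoms: trimethylsulfonium iodide, C[S+](C)C.[I-]
Why: Corey–Chaykovsky epoxidation, in which the sulfonium methylide adds to the non-enolisable aldehyde and the betaine closes to the terminal epoxide (racemic) under basic conditions that the MOM ethers and the alkene tolerate.

Step 6
Reactants: 9 methyl 2,4-dihydroxybenzoate
Product: 10 methyl 2-hydroxy-4-(methoxymethoxy)benzoate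
Conditions: MOMCl (1.1 equiv), K2CO3, acetone, 0 °C → rt
Reagents that add atoms: chloromethyl methyl ether (MOMCl), COCCl
Why: Selective Williamson-type acetal protection, the free 4-OH reacting while the 2-OH, hydrogen-bonded to the ester carbonyl, should stay untouched with one equivalent of reagent.

Step 7
Reactants: 8 rac-2-[4-methoxy-2,3-bis(methoxymethoxy)-5-(2-methylbut-3-en-2-yl)phenyl]oxirane; 10 methyl 2-hydroxy-4-(methoxymethoxy)benzoate
Product: 11 rac-methyl 2-{2-hydroxy-2-[4-methoxy-2,3-bis(methoxymethoxy)-5-(2-methylbut-3-en-2-yl)phenyl]ethoxy}-4-(methoxymethoxy)benzoate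
Conditions: Cs2CO3 (0.2 equiv), 10 (1.3 equiv), DMF, 80 °C
Reagents that add atoms: none
Why: Base-catalysed phenolysis of an aryl oxirane (SN2 epoxide opening), in which the phenoxide should attack the unhindered CH2 terminus and not the ortho-substituted benzylic carbon under aprotic, non-acidic conditions, proton transfer from further phenol turning the base over.

Step 8
Reactants: 11 rac-methyl 2-{2-hydroxy-2-[4-methoxy-2,3-bis(methoxymethoxy)-5-(2-methylbut-3-en-2-yl)phenyl]ethoxy}-4-(methoxymethoxy)benzoate
Product: 12 rac-2-{2-hydroxy-2-[4-methoxy-2,3-bis(methoxymethoxy)-5-(2-methylbut-3-en-2-yl)phenyl]ethoxy}-4-(methoxymethoxy)benzoic acid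
Conditions: LiOH (3 equiv), THF/MeOH/H2O, 40 °C; then cold dilute HCl to pH 4
Reagents that add atoms: lithium hydroxide, [Li+].[OH-]
Why: Ester saponification with hydroxide, to which the MOM ethers are inert, any transesterified or lactonised material from step 7 converging on the same hydroxy acid.

Step 9
Reactants: 12 rac-2-{2-hydroxy-2-[4-methoxy-2,3-bis(methoxymethoxy)-5-(2-methylbut-3-en-2-yl)phenyl]ethoxy}-4-(methoxymethoxy)benzoic acid
Product: 13 rac-2-{2-chloro-2-[4-methoxy-2,3-bis(methoxymethoxy)-5-(2-methylbut-3-en-2-yl)phenyl]ethoxy}-4-(methoxymethoxy)benzoyl chloride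
Conditions: 1-chloro-N,N,2-trimethylprop-1-en-1-amine (2.1 equiv), CH2Cl2, 0 °C → rt; evaporated under vacuum and used at once without chromatography
Reagents that add atoms: 1-chloro-N,N,2-trimethylprop-1-en-1-amine, CC(C)=C(Cl)N(C)C
Why: Deoxychlorination with an alpha-chloroenamine, which should turn the carboxylic acid into the acid chloride and the benzylic alcohol into the chloride while releasing only a neutral amide, so that no HCl arises to cleave the MOM ethers.

Step 10
Reactants: 13 rac-2-{2-chloro-2-[4-methoxy-2,3-bis(methoxymethoxy)-5-(2-methylbut-3-en-2-yl)phenyl]ethoxy}-4-(methoxymethoxy)benzoyl chloride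
Product: 14 (3S)-7-(methoxymethoxy)-3-[4-methoxy-2,3-bis(methoxymethoxy)-5-(2-methylbut-3-en-2-yl)phenyl]chroman-4-one
Conditions: NiCl2(dme) (15 mol%), (4R,4'R)-2,2'-(propane-2,2-diyl)bis(4-phenyl-4,5-dihydrooxazole) (33 mol%), Mn powder (3 equiv), 3 Å molecular sieves, THF/DMA (7:3), slow addition of 13 to a final 0.01 M, 0 → 20 °C; filtration, pH 7 buffer wash, neutral silica
Reagents that add atoms: none
Why: Proposed new method: zerovalent nickel (from NiCl2(dme) and Mn) carrying the chiral bis(oxazoline) should insert into the aroyl C–Cl bond, a low-valent nickel species then abstracts chlorine from the weak, electron-rich benzylic C–Cl bond to give a planar benzylic radical at C3 that has lost its configuration, and capture of this radical by the ligated acylnickel centre followed by reductive elimination from trivalent nickel forms C3–C4. The closest known reaction type is the nickel/bis(oxazoline)-catalysed, manganese-driven enantioconvergent reductive coupling of acid chlorides with racemic secondary benzylic chlorides, known between two molecules and for aliphatic acid chlorides but not within one molecule or with an aroyl chloride. Ring C closes when the tethered radical meets the acyl carbon, formally a 6-exo capture that passes through a seven-membered acyl(benzyl)nickelacycle and contracts to the six-membered ring on reductive elimination. The new stereocentre C3 is set by the ligand alone, which distinguishes the two faces of the planar radical at capture and reductive elimination, so both enantiomers of 13 should converge on (3S)-14. The step needs ring closure to outrun beta-aryloxy elimination from benzylnickel species, benzylic dimerisation and decarbonylation of the aroylnickel, which the short ortho-phenylene ether tether, high dilution with slow addition and low temperature should secure. No base is present, so the enolisable alpha-aryl ketone keeps its configuration, and an aroyl chloride cannot divert to a ketene.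

Step 11
Reactants: 14 (3S)-7-(methoxymethoxy)-3-[4-methoxy-2,3-bis(methoxymethoxy)-5-(2-methylbut-3-en-2-yl)phenyl]chroman-4-one
Product: 15 (3S)-3-[2,3-dihydroxy-4-methoxy-5-(2-methylbut-3-en-2-yl)phenyl]-7-hydroxychroman-4-one (CNP0134633.1)
Conditions: ZnBr2 (3.3 equiv), n-PrSH (6 equiv), CH2Cl2, 0 °C, 10–15 min, Ar, dark; pH 7 phosphate buffer quench
Reagents that add atoms: none
Why: Lewis acid–thiol cleavage of the three MOM acetals, in which ZnBr2 activates each acetal and the thiol traps the methoxymethyl cation in a fast, cold, base-free reaction that should leave the C3–H, the aryl ketone, the methyl ether and the unconjugated vinyl group untouched.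

**Compound list**
1 | 2,3,4-trihydroxybenzaldehyde | O=Cc1ccc(O)c(O)c1O | starting material
2 | prenyl bromide (1-bromo-3-methylbut-2-ene) | CC(C)=CCBr | starting material
3 | 2,3-dihydroxy-4-[(3-methylbut-2-en-1-yl)oxy]benzaldehyde | O=Cc1ccc(OCC=C(C)C)c(O)c1O | intermediate
4 | 2,3-bis(methoxymethoxy)-4-[(3-methylbut-2-en-1-yl)oxy]benzaldehyde | O=Cc1ccc(OCC=C(C)C)c(OCOC)c1OCOC | intermediate
5 | 5,6-bis(methoxymethoxy)-3-(2-methylbut-3-en-2-yl)-4-oxocyclohexa-1,5-diene-1-carbaldehyde (ortho-dienone, racemic, not isolated) | O=CC1=CC(C(C)(C)C=C)C(=O)C(OCOC)=C1OCOC | intermediate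
6 | 4-hydroxy-2,3-bis(methoxymethoxy)-5-(2-methylbut-3-en-2-yl)benzaldehyde | O=Cc1cc(C(C)(C)C=C)c(O)c(OCOC)c1OCOC | intermediate
7 | 4-methoxy-2,3-bis(methoxymethoxy)-5-(2-methylbut-3-en-2-yl)benzaldehyde | O=Cc1cc(C(C)(C)C=C)c(OC)c(OCOC)c1OCOC | intermediate
8 | rac-2-[4-methoxy-2,3-bis(methoxymethoxy)-5-(2-methylbut-3-en-2-yl)phenyl]oxirane | C=CC(C)(C)c1cc(C2CO2)c(OCOC)c(OCOC)c1OC | intermediate
9 | methyl 2,4-dihydroxybenzoate | COC(=O)c1ccc(O)cc1O | starting material
10 | methyl 2-hydroxy-4-(methoxymethoxy)benzoate | COC(=O)c1ccc(OCOC)cc1O | intermediate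
11 | rac-methyl 2-{2-hydroxy-2-[4-methoxy-2,3-bis(methoxymethoxy)-5-(2-methylbut-3-en-2-yl)phenyl]ethoxy}-4-(methoxymethoxy)benzoate | C=CC(C)(C)c1cc(C(O)COc2cc(OCOC)ccc2C(=O)OC)c(OCOC)c(OCOC)c1OC | intermediate
12 | rac-2-{2-hydroxy-2-[4-methoxy-2,3-bis(methoxymethoxy)-5-(2-methylbut-3-en-2-yl)phenyl]ethoxy}-4-(methoxymethoxy)benzoic acid | C=CC(C)(C)c1cc(C(O)COc2cc(OCOC)ccc2C(=O)O)c(OCOC)c(OCOC)c1OC | intermediate
13 | rac-2-{2-chloro-2-[4-methoxy-2,3-bis(methoxymethoxy)-5-(2-methylbut-3-en-2-yl)phenyl]ethoxy}-4-(methoxymethoxy)benzoyl chloride | C=CC(C)(C)c1cc(C(Cl)COc2cc(OCOC)ccc2C(=O)Cl)c(OCOC)c(OCOC)c1OC | intermediate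
14 | (3S)-7-(methoxymethoxy)-3-[4-methoxy-2,3-bis(methoxymethoxy)-5-(2-methylbut-3-en-2-yl)phenyl]chroman-4-one | C=CC(C)(C)c1cc([C@H]2COc3cc(OCOC)ccc3C2=O)c(OCOC)c(OCOC)c1OC | intermediate
15 | (3S)-3-[2,3-dihydroxy-4-methoxy-5-(2-methylbut-3-en-2-yl)phenyl]-7-hydroxychroman-4-one | C=CC(C)(C)c1cc([C@H]2COc3cc(O)ccc3C2=O)c(O)c(O)c1OC | target

**Step count**
Total: 11 steps. Longest linear sequence: 10 steps (steps 1–5 and 7–11); step 6 is the one-step side branch.

**Steps most likely to fail**

Step 10 (proposed new method). The tethered benzylnickel or radical may undergo beta-aryloxy elimination, dimerise, or lose CO before ring closure, or the ligand may discriminate the faces of the radical poorly.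

The fallback uses known chemistry, sets out from 7 and returns at 14.
- Baeyer–Villiger oxidation of 7 (mCPBA, NaHCO3, CH2Cl2, 0 °C, migration of the electron-rich aryl group) should give 4-methoxy-2,3-bis(methoxymethoxy)-5-(2-methylbut-3-en-2-yl)phenyl formate F1.
- Methanolysis (K2CO3, MeOH) would give the corresponding phenol F2.
- Triflation (Tf2O, pyridine, CH2Cl2, 0 °C) would give the aryl trifluoromethanesulfonate F3.
- Commercial 7-hydroxychroman-4-one would be protected (MOMCl, i-Pr2NEt) as 7-(methoxymethoxy)chroman-4-one F4.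
- Palladium-catalysed ketone alpha-arylation of F4 with F3 (Pd(OAc)2, XPhos, K3PO4, toluene, 80 °C) should give the racemic tri-MOM isoflavanone F5.
- Asymmetric transfer hydrogenation with dynamic kinetic resolution (RuCl(p-cymene)[(S,S)-TsDPEN], HCO2H/Et3N, 40 °C) follows. The amine equilibrates C3 through the enol while the catalyst reduces one enantiomer, and by analogy with simple aryl ketones this antipode should give the cis-(3S,4S)-isoflavan-4-ol F6.
- Buffered Dess–Martin oxidation (NaHCO3, CH2Cl2, 0 °C) would return ketone 14 with C3 intact.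

Step 9. The acyl chloride formed first may acylate the neighbouring carbinol to a seven-membered lactone before the alcohol is chlorinated.

The fallback stages the two activations, sets out from 12 and returns at 13.
- TBSCl (1.05 equiv) with Et3N in CH2Cl2 at 0 °C should silylate only the carboxylic acid, giving the hydroxy tert-butyldimethylsilyl ester F7.
- The alpha-chloroenamine (1.1 equiv) would then chlorinate the carbinol with the carboxyl masked, giving the chloro tert-butyldimethylsilyl ester F8.
- Oxalyl chloride with catalytic DMF (CH2Cl2, 0 °C) should convert the silyl ester directly into the acid chloride under neutral conditions, giving 13.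

Step 3. At 190 °C the ortho-hydroxy 1,1-dimethylallyl product may rearrange further (abnormal Claisen/ene pathway), cyclise onto the alkene, or lose the prenyl group.

The fallback installs the side chain by cross-coupling, sets out from 1 and returns at 7.
- Borate-directed selective 4-O-methylation of 1 (Na2B4O7, NaOH, Me2SO4, H2O) should give 2,3-dihydroxy-4-methoxybenzaldehyde F9.
- Bis-protection (MOMCl, i-Pr2NEt) would give 4-methoxy-2,3-bis(methoxymethoxy)benzaldehyde F10.
- Bromination (NBS, MeCN, 0 °C) at C5, which is ortho to OMe, para to the 2-OMOM group and meta to the aldehyde, would give 5-bromo-4-methoxy-2,3-bis(methoxymethoxy)benzaldehyde F11.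
- A gamma-selective Suzuki–Miyaura coupling of F11 with 3-methylbut-2-enylboronic acid pinacol ester (Pd(OAc)2, a bulky dialkylbiarylphosphine chosen for the branched product, K3PO4, THF/H2O) should give 7.

**Further compounds**
F1 | step 10 | 4-methoxy-2,3-bis(methoxymethoxy)-5-(2-methylbut-3-en-2-yl)phenyl formate | C=CC(C)(C)c1cc(OC=O)c(OCOC)c(OCOC)c1OC
F2 | step 10 | 4-methoxy-2,3-bis(methoxymethoxy)-5-(2-methylbut-3-en-2-yl)phenol | C=CC(C)(C)c1cc(O)c(OCOC)c(OCOC)c1OC
F3 | step 10 | 4-methoxy-2,3-bis(methoxymethoxy)-5-(2-methylbut-3-en-2-yl)phenyl trifluoromethanesulfonate | C=CC(C)(C)c1cc(OS(=O)(=O)C(F)(F)F)c(OCOC)c(OCOC)c1OC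
F4 | step 10 | 7-(methoxymethoxy)chroman-4-one | O=C1CCOc2cc(OCOC)ccc21
F5 | step 10 | rac-7-(methoxymethoxy)-3-[4-methoxy-2,3-bis(methoxymethoxy)-5-(2-methylbut-3-en-2-yl)phenyl]chroman-4-one | C=CC(C)(C)c1cc(C2COc3cc(OCOC)ccc3C2=O)c(OCOC)c(OCOC)c1OC
F6 | step 10 | (3S,4S)-7-(methoxymethoxy)-3-[4-methoxy-2,3-bis(methoxymethoxy)-5-(2-methylbut-3-en-2-yl)phenyl]chroman-4-ol (cis) | O[C@H]1[C@@H](c2cc(C(C)(C)C=C)c(OC)c(OCOC)c2OCOC)COc2cc(OCOC)ccc21
F7 | step 9 | rac-tert-butyldimethylsilyl 2-{2-hydroxy-2-[4-methoxy-2,3-bis(methoxymethoxy)-5-(2-methylbut-3-en-2-yl)phenyl]ethoxy}-4-(methoxymethoxy)benzoate | C=CC(C)(C)c1cc(C(O)COc2cc(OCOC)ccc2C(=O)O[Si](C)(C)C(C)(C)C)c(OCOC)c(OCOC)c1OC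
F8 | step 9 | rac-tert-butyldimethylsilyl 2-{2-chloro-2-[4-methoxy-2,3-bis(methoxymethoxy)-5-(2-methylbut-3-en-2-yl)phenyl]ethoxy}-4-(methoxymethoxy)benzoate | C=CC(C)(C)c1cc(C(Cl)COc2cc(OCOC)ccc2C(=O)O[Si](C)(C)C(C)(C)C)c(OCOC)c(OCOC)c1OC
F9 | step 3 | 2,3-dihydroxy-4-methoxybenzaldehyde | O=Cc1ccc(OC)c(O)c1O
F10 | step 3 | 4-methoxy-2,3-bis(methoxymethoxy)benzaldehyde | O=Cc1ccc(OC)c(OCOC)c1OCOC
F11 | step 3 | 5-bromo-4-methoxy-2,3-bis(methoxymethoxy)benzaldehyde | O=Cc1cc(Br)c(OC)c(OCOC)c1OCOC
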